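**Route proposal for CNP0221003.1 (27), built around the Cope rearrangement of an endo-alkenyl bicyclo[3.1.0]hexenone**

Target numbering (C1–C8) is used for the corresponding atoms of all intermediates.

## Structural features

CNP0221003.1 (27) is a bicyclo[3.2.1]oct-2-en-8-one: a six-membered ring C1–C2–C3–C4–C5–C8 and a five-membered ring C1–C8–C5–C6–C7 share the ketone bridge C8 and the two quaternary bridgeheads C1 (allyl) and C5 (methoxy). The six-membered ring carries the methyl enol ether C2=C3 and, at C4, an acetoxy group on the face of the C8 bridge. The five-membered ring carries the exo 3,4-dimethoxyphenyl group at C6 and the endo methyl group at C7, so C4, C5, C6 and C7 form an unbroken row of stereocentres closed by C1. Fragile points are the enol ether (acid), the allylic acetate beside it (ionisation to a 2-methoxyallyl cation, acyl loss or migration under base), the strained ketone between two quaternary α-carbons (nucleophiles, peracids) and the terminal alkene (a competitor in carbene, iodonium and palladium chemistry). The real difficulty is the fully substituted, oxygenated C5 wedged between the C4 acetate and the C6 aryl group, on a skeleton where no stereocentre can be corrected later by epimerisation. The key step uses the pattern enol ether C2=C3 / σ bond C4–C5 / alkene C6=C7 around C1: read backwards as a [3,3] shift it gives a cyclopropane C1–C2–C7 fused to a 2-methoxycyclopentenone (C1–C8–C5=C6–C7) with an endo 2-acetoxy-1-methoxyvinyl group on C2. In that precursor the configuration of C4 is stored as a double-bond geometry (acetoxy cis to the cyclopropane, trans to methoxy). Enolisation and acylation of an aldehyde would not favour this geometry, because chelation and sterics place the two oxygen atoms cis, so the route takes it from a stereospecific anti addition to an alkyne. A check of the descriptors shows that the endo-alkenyl ketone 21 and the dienone 22 correspond to 27 at C1, C4 and C5, so no structure needs correction.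

## Logic of the disconnections

27 ⇒ 24 (through 26 and 25). The C=C bond of the allyl group is cut by a carbonyl olefination, and the aldehyde is taken back to a silyl-protected primary alcohol. A terminal alkene cannot be carried through carbene transfer, iodolactonisation or aryl-palladium chemistry. The side arm becomes an inert two-carbon spectator from step 1 on. The last three steps must spare the C4 acetate, the enol ether and the C8 ketone.

24 ⇒ 22 + 23. The bonds C6–aryl and C7–H are cut; both are delivered syn to the exo face of the strained alkene C6=C7. Two stereocentres and the aryl ring disappear, and 22 keeps only C1, C4 and C5. The forward step needs aryl transfer to the less substituted C6, exo attack, and hydride capture of a tertiary alkylpalladium before β-hydride loss toward the methyl group.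

22 ⇒ 21. The bond C4–C5 is cut and C2–C7 is re-formed (retro-Cope). The six-membered ring and the stereocentres C4 and C5 are exchanged for a cyclopropane and one alkene geometry. The forward step needs the alkenyl group endo, the acetoxy group cis to the cyclopropane, and a substrate that survives heating.

21 ⇒ 20. The enol C4–O bond is cut back to a C4–I bond. Acylation of an aldehyde enolate would give mainly the other geometry, whereas substitution of a geometrically defined alkenyl iodide retains it. The geometry is then carried by a base-stable group through the ring construction. The forward step needs a retentive copper-mediated C–O coupling below the rearrangement temperature.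

20 ⇒ 18 (through 19). The ring bond C5=C6 is cut by an intramolecular phosphonate olefination, and the C6 aldehyde is masked as its dimethyl acetal. The α-methoxy enone arises in one step with no separate α-oxygenation. The forward steps need the C8 acyl and C6 formyl groups cis on the cyclopropane, and acid and base mild enough for the iodo enol ether.

18 ⇒ 16 + 17. The bond C8–C5 is cut (acylation of a phosphonate carbanion). C5 and its methoxy group come from a one-carbon building block. The forward step needs a hindered ester that still acylates and a vinyl iodide that tolerates the carbanion.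

16 ⇒ 14 (through 15). The enol O–CH3 bond and the ester C8–OCH3 bond are cut and the ring O–C8 bond is re-formed. The lactone ring holds the C3 oxygen, and on opening releases an enolate of fixed geometry. The forward step needs an aprotic ring opening and methylation on oxygen.

14 ⇒ 13. The bonds O–C3 and C4–I are cut (anti addition across a C≡C bond). Iodine enters trans to the ring oxygen, that is cis to the cyclopropane; this is the origin of the C4 configuration of 27. The geometry comes from a stereospecific addition and not from an equilibrium. The forward step needs 5-exo-dig closure, which the cis carboxyl and ethynyl groups allow.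

13 ⇒ 10 (through 12 and 11). The acid is taken back to a primary alcohol, the alkyne (which brings in C4) to a lactol, and the lactol to a lactone. Both functions are stored in one cis-fused lactone, which also locks C2 against epimerisation. The forward homologation must not epimerise the cyclopropyl aldehyde form.

10 ⇒ 6 + 7 (through 9 and 8). The cyclopropane bonds C2–C1 and C2–C7 are cut (intramolecular carbene addition through an ester tether). C1, C2 and C7 and the absolute configuration come from an achiral Z alkene in one step. The forward step needs an enantioselective catalyst that accepts a tetrasubstituted alkene.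

6 ⇒ 3 (through 5 and 4). The C7–CH3 bond is cut (cross-coupling of an enol sulfonate) and the allylic alcohol is taken back to an ester. The Z tetrasubstituted alkene comes from a β-keto ester. The forward steps need an E-selective enol sulfonylation and a coupling with retention.

3 ⇒ 1 + 2. The C1–CH2 bond is cut (enolate alkylation), leaving two purchasable building blocks. The forward step needs C-alkylation rather than O-alkylation.

## Other disconnections considered

Alternative 1: The cut is C5–C6, with the methoxy group arriving at C5 in the same event. Forward, Rh2(OAc)4 would generate a carbenoid at C5 between the C4 and C8 carbonyls; the ether oxygen of the C1 side arm would add to it, and the [2,3] shift of the oxonium ylide would form C5–C6 and close the five-membered ring to the 7-methylidene-4,8-dione A1.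
- In favour: the oxygenated quaternary C5 and the C6 aryl centre are made in one mild catalytic step. The aryl group is in place before the bicycle closes, so no intermolecular carbopalladation between two quaternary carbons is needed; on this point it is better than the chosen plan. The count of one ring, one C–C bond and two stereocentres equals that of the Cope step.
- Against: A1 has a methylene at C3, so the C3 oxygen, the C2=C3 unsaturation and a face-selective reduction at C4 would all still have to be introduced beside a second ketone. The exocyclic alkene would have to be reduced from the exo face. The allyl group, a [1,2] shift and C–H insertion would compete for the carbenoid. The absolute configuration would have to come from a quaternary C1 made earlier.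
- Comparison: structurally, the chosen plan delivers the C4 oxygen and the enol ether in the key step itself. Mechanistically, a concerted pericyclic shift is less exposed to side channels than a free ylide. In step economy the alternative would lose after the key step what it gains before it.

Alternative 2: The cuts are C1–C2 and C4–C5. Forward, Me3SiOTf would ionise a chiral silyloxyacrolein acetal (auxiliary as the single enantiomer that gives the ring configuration drawn) to a 1-alkoxy-2-silyloxyallyl cation, which would add across the termini of a cyclopentadienone ketal and close the six-membered ring to the bicyclic C3 ketone A2.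
- In favour: this is the most convergent plan, with two C–C bonds and the bicycle formed in one intermolecular union of two fragments of similar size, and a shorter longest linear sequence; here it is better than the chosen plan. The C4 oxygen comes with the auxiliary. The C6=C7 methyl alkene is the same handle as in 22, so the endgame is equal.
- Against: two unsymmetrical partners must join with one regiochemistry, alkoxy terminus to C5. Both new bonds end at fully substituted diene carbons. The compact or extended transition state decides C4, and facial control rests on an auxiliary attached to a planar cation. Afterwards the C3 ketone would have to become the enol ether toward C2, against the more acidic C4–H. The ether would have to be exchanged for acetate, and the C8 ketal hydrolysed beside an enol ether.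
- Comparison: the chosen plan is longer but intramolecular, so regiochemistry and both new stereocentres are fixed by ring constraints and one alkene geometry.

Alternative 3: The cut is C5–C8. Forward, a triazolium-derived carbene would turn the C1 aldehyde (C8) into an acyl anion equivalent that adds across a cycloheptenone ring to the C5 ketone, closing both rings at once to the bridgehead alcohol A3.
- In favour: A3 is one O-methylation away from 27, so post-key-step economy is better than in the chosen plan. Two rings form in one metal-free step, and the configuration of C5 is dictated by the bridge.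
- Against: the step makes only one C–C bond and one stereocentre. C1, C4, C6 and C7 would have to be set beforehand on a flexible seven-membered ring. The aldehyde sits on a quaternary carbon, and benzoin addition to a ketone is reversible. The α-acetoxy ketone is exposed to elimination, acyl migration and epimerisation under azolium/base conditions. Methylation of a hindered tertiary α-ketol invites retro-benzoin or ketol shift.
- Comparison: the chosen plan creates C4 and C5 stereospecifically and sets C1/C2/C7 with one catalytic step. The alternative moves the whole stereochemical burden to the substrate and is equal or better only after the key step.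

Key step: step 17

Assumption: compounds 1, 2, 17, the Ohira–Bestmann reagent and Rh2(4S-MPPIM)4 (dirhodium tetrakis[methyl 1-(3-phenylpropanoyl)-2-oxoimidazolidine-4(S)-carboxylate]) are taken as purchasable. The 4S catalyst is taken to give the lactone enantiomer drawn, by analogy with Z-substituted allylic diazoacetates; if the sense is opposite, the 4R catalyst is used.

## Steps

Step 1
Reactants: 1 methyl 4,4-dimethoxy-3-oxobutanoate; 2 tert-butyl(2-iodoethoxy)dimethylsilane
Product: 3 methyl 2-[2-(tert-butyldimethylsilyloxy)ethyl]-4,4-dimethoxy-3-oxobutanoate (racemic)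
Conditions: NaH, THF/DMF, 0 → 50 °C
Reagents that add atoms: none
Why: Acetoacetic-ester-type C-alkylation of the β-keto ester enolate with a primary iodide; the new stereocentre becomes sp2 in step 2, so the racemate suffices.

Step 2
Reactants: 3 methyl 2-[2-(tert-butyldimethylsilyloxy)ethyl]-4,4-dimethoxy-3-oxobutanoate
Product: 4 methyl (2E)-2-[2-(tert-butyldimethylsilyloxy)ethyl]-4,4-dimethoxy-3-(4-methylbenzenesulfonyloxy)but-2-enoate
Conditions: TsCl, N-methylimidazole, Et3N, MeCN, 0 °C → rt
Reagents that add atoms: p-toluenesulfonyl chloride, Cc1ccc(cc1)S(Cl)(=O)=O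
Why: O-sulfonylation of the amine-generated, non-chelated enolate, which prefers the enolate oxygen anti to the ester carbonyl, should give the E enol tosylate (tosyloxy trans to ester, dimethoxymethyl cis to ester); lithium-free conditions avoid the chelated Z enolate.

Step 3
Reactants: 4 methyl (2E)-2-[2-(tert-butyldimethylsilyloxy)ethyl]-4,4-dimethoxy-3-(4-methylbenzenesulfonyloxy)but-2-enoate
Product: 5 methyl (2Z)-2-[2-(tert-butyldimethylsilyloxy)ethyl]-4,4-dimethoxy-3-methylbut-2-enoate
Conditions: MeZnCl, PdCl2(dppf) (cat.), THF, 50 °C
Reagents that add atoms: methylzinc chloride, C[Zn]Cl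
Why: Negishi cross-coupling of an enol tosylate proceeds with retention, so methyl takes the place trans to the ester and the ester and dimethoxymethyl groups stay cis, the geometry needed for an all-cis cyclopropane.

Step 4
Reactants: 5 methyl (2Z)-2-[2-(tert-butyldimethylsilyloxy)ethyl]-4,4-dimethoxy-3-methylbut-2-enoate
Product: 6 (2Z)-2-[2-(tert-butyldimethylsilyloxy)ethyl]-4,4-dimethoxy-3-methylbut-2-en-1-ol
Conditions: i-Bu2AlH (2.2 equiv), CH2Cl2, −78 °C; Rochelle salt work-up
Reagents that add atoms: none
Why: 1,2-Reduction of the conjugated ester to the allylic alcohol; acetal and silyl ether are inert at −78 °C and the alkene geometry is untouched.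

Step 5
Reactants: 6 (2Z)-2-[2-(tert-butyldimethylsilyloxy)ethyl]-4,4-dimethoxy-3-methylbut-2-en-1-ol; 7 bromoacetyl bromide
Product: 8 (2Z)-2-[2-(tert-butyldimethylsilyloxy)ethyl]-4,4-dimethoxy-3-methylbut-2-en-1-yl bromoacetate
Conditions: pyridine, CH2Cl2, 0 °C
Reagents that add atoms: none
Why: Acylation of the primary allylic alcohol with an acid bromide; the base keeps the medium non-acidic for the acetal.

Step 6
Reactants: 8 (2Z)-2-[2-(tert-butyldimethylsilyloxy)ethyl]-4,4-dimethoxy-3-methylbut-2-en-1-yl bromoacetate
Product: 9 (2Z)-2-[2-(tert-butyldimethylsilyloxy)ethyl]-4,4-dimethoxy-3-methylbut-2-en-1-yl diazoacetate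
Conditions: TsNHNHTs, DBU, THF, 0 °C
Reagents that add atoms: N,N′-ditosylhydrazine, Cc1ccc(cc1)S(=O)(=O)NNS(=O)(=O)c1ccc(C)cc1
Why: N-Alkylation of the bis-sulfonyl hydrazide by the bromoacetate and base-induced loss of two sulfinate groups gives the diazoacetate without diazoacetyl chloride or azide transfer reagents.

Step 7
Reactants: 9 (2Z)-2-[2-(tert-butyldimethylsilyloxy)ethyl]-4,4-dimethoxy-3-methylbut-2-en-1-yl diazoacetate
Product: 10 (1S,5R,6S)-5-[2-(tert-butyldimethylsilyloxy)ethyl]-6-(dimethoxymethyl)-6-methyl-3-oxabicyclo[3.1.0]hexan-2-one (dimethoxymethyl on the lactone face)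
Conditions: Rh2(4S-MPPIM)4 (1 mol %), CH2Cl2, reflux, slow addition of 9
Reagents that add atoms: none
Why: Intramolecular cyclopropanation of an allylic diazoacetate by a chiral dirhodium carboxamidate carbenoid: the addition is concerted and syn, so the Z alkene places the C8 and C6 carbons cis, the five-membered lactone tether forces the carbenoid carbonyl (C3) onto the same face, and the catalyst selects the alkene face, which fixes C1, C2 and C7 together.

Step 8
Reactants: 10 (1S,5R,6S)-5-[2-(tert-butyldimethylsilyloxy)ethyl]-6-(dimethoxymethyl)-6-methyl-3-oxabicyclo[3.1.0]hexan-2-one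
Product: 11 (1S,5R,6S)-5-[2-(tert-butyldimethylsilyloxy)ethyl]-6-(dimethoxymethyl)-6-methyl-3-oxabicyclo[3.1.0]hexan-2-ol (anomeric mixture)
Conditions: i-Bu2AlH (1.1 equiv), CH2Cl2, −78 °C
Reagents that add atoms: none
Why: Partial reduction of the γ-lactone stops at the lactol because the aluminium hemiacetal is stable at −78 °C; the ring keeps C2 from epimerising.

Step 9
Reactants: 11 (1S,5R,6S)-5-[2-(tert-butyldimethylsilyloxy)ethyl]-6-(dimethoxymethyl)-6-methyl-3-oxabicyclo[3.1.0]hexan-2-ol
Product: 12 [(1R,2S,3S)-1-[2-(tert-butyldimethylsilyloxy)ethyl]-2-(dimethoxymethyl)-3-ethynyl-2-methylcyclopropyl]methanol (CH2OH, dimethoxymethyl and ethynyl mutually cis)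
Conditions: dimethyl (1-diazo-2-oxopropyl)phosphonate, K2CO3, MeOH, 0 °C → rt
Reagents that add atoms: dimethyl (1-diazo-2-oxopropyl)phosphonate, COP(=O)(OC)C(=[N+]=[N-])C(C)=O
Why: Seyferth–Gilbert homologation in its Ohira–Bestmann form converts the aldehyde form of the lactol into the terminal alkyne (adding C4) and frees the C8 alcohol; the aldehyde is only a fleeting minor component, which limits base epimerisation at C2.

Step 10
Reactants: 12 [(1R,2S,3S)-1-[2-(tert-butyldimethylsilyloxy)ethyl]-2-(dimethoxymethyl)-3-ethynyl-2-methylcyclopropyl]methanol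
Product: 13 (1R,2S,3R)-1-[2-(tert-butyldimethylsilyloxy)ethyl]-2-(dimethoxymethyl)-3-ethynyl-2-methylcyclopropane-1-carboxylic acid
Conditions: TEMPO (cat.), NaOCl (cat.), NaClO2, MeCN/phosphate buffer pH 6.7, 35 °C
Reagents that add atoms: sodium chlorite, [Na+].[O-]Cl=O
Why: Oxoammonium oxidation to the aldehyde and chlorite oxidation to the acid in one pot at near-neutral pH, which acetal, alkyne and silyl ether tolerate; no stereocentre is touched (the descriptor at C3 changes by priority only).

Step 11
Reactants: 13 (1R,2S,3R)-1-[2-(tert-butyldimethylsilyloxy)ethyl]-2-(dimethoxymethyl)-3-ethynyl-2-methylcyclopropane-1-carboxylic acid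
Product: 14 (1R,4E,5R,6S)-1-[2-(tert-butyldimethylsilyloxy)ethyl]-6-(dimethoxymethyl)-4-(iodomethylidene)-6-methyl-3-oxabicyclo[3.1.0]hexan-2-one
Conditions: iodine, NaHCO3, MeCN, 0 °C, dark
Reagents that add atoms: iodine, [I][I]
Why: Iodolactonisation of a 4-pentynoic acid unit: the carboxylate attacks the iodonium-activated alkyne 5-exo-dig and anti, so iodine ends trans to the ring oxygen and therefore cis to the cyclopropane; this anti addition is the source of the later C4 configuration.

Step 12
Reactants: 14 (1R,4E,5R,6S)-1-[2-(tert-butyldimethylsilyloxy)ethyl]-6-(dimethoxymethyl)-4-(iodomethylidene)-6-methyl-3-oxabicyclo[3.1.0]hexan-2-one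
Product: 16 methyl 1-[2-(tert-butyldimethylsilyloxy)ethyl]-2-(dimethoxymethyl)-3-[(E)-2-iodo-1-methoxyethenyl]-2-methylcyclopropane-1-carboxylate (ester/acetal/alkenyl groups mutually cis; ring configuration as in 13), via potassium iodoenolate 15 (not isolated)
Conditions: KOMe (1.05 equiv), 18-crown-6, THF, −78 °C; then MeOTf, −78 → −20 °C
Reagents that add atoms: potassium methoxide, [K+].[O-]C; methyl trifluoromethanesulfonate, COS(=O)(=O)C(F)(F)F
Why: Methoxide opens the enol lactone (an activated ester) at C8 and releases the ketone enolate with the double-bond geometry of the ring (oxygen trans to iodine); without a proton source the enolate cannot isomerise, and a crown-separated potassium enolate with a hard methylating agent should react at oxygen, giving the E iodo enol ether.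

Step 13
Reactants: 16 methyl 1-[2-(tert-butyldimethylsilyloxy)ethyl]-2-(dimethoxymethyl)-3-[(E)-2-iodo-1-methoxyethenyl]-2-methylcyclopropane-1-carboxylate; 17 diethyl (methoxymethyl)phosphonate
Product: 18 diethyl (2-{1-[2-(tert-butyldimethylsilyloxy)ethyl]-2-(dimethoxymethyl)-3-[(E)-2-iodo-1-methoxyethenyl]-2-methylcyclopropyl}-1-methoxy-2-oxoethyl)phosphonate (epimers at the phosphorus-bearing carbon; ring configuration unchanged)
Conditions: 17, LDA (2.2 equiv each), THF, −78 °C; then 16, −78 → −30 °C; NH4Cl
Reagents that add atoms: none
Why: Claisen-type acylation of the α-lithiated phosphonate by the methyl ester forms C8–C5 with the methoxy group already on C5; the β-keto phosphonate is deprotonated as formed, which prevents double addition, and the alkenyl iodide is not attacked by this stabilised carbanion at low temperature.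

Step 14
Reactants: 18 diethyl (2-{1-[2-(tert-butyldimethylsilyloxy)ethyl]-2-(dimethoxymethyl)-3-[(E)-2-iodo-1-methoxyethenyl]-2-methylcyclopropyl}-1-methoxy-2-oxoethyl)phosphonate
Product: 19 diethyl (2-{1-[2-(tert-butyldimethylsilyloxy)ethyl]-2-formyl-3-[(E)-2-iodo-1-methoxyethenyl]-2-methylcyclopropyl}-1-methoxy-2-oxoethyl)phosphonate
Conditions: PPTS (cat.), acetone/H2O 10:1, 35 °C
Reagents that add atoms: water, O
Why: Mild acid hydrolysis of the dimethyl acetal, whose oxocarbenium ion is cyclopropyl-stabilised; the iodine-deactivated enol ether and the primary silyl ether should hydrolyse much more slowly.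

Step 15
Reactants: 19 diethyl (2-{1-[2-(tert-butyldimethylsilyloxy)ethyl]-2-formyl-3-[(E)-2-iodo-1-methoxyethenyl]-2-methylcyclopropyl}-1-methoxy-2-oxoethyl)phosphonate
Product: 20 1-[2-(tert-butyldimethylsilyloxy)ethyl]-6-endo-[(E)-2-iodo-1-methoxyethenyl]-3-methoxy-5-methylbicyclo[3.1.0]hex-3-en-2-one (iodine cis to the cyclopropane; absolute configuration as in the SMILES)
Conditions: K2CO3, 18-crown-6, toluene, rt
Reagents that add atoms: none
Why: Intramolecular Horner–Wadsworth–Emmons olefination between the β-keto phosphonate and the non-enolisable cis aldehyde closes the cyclopentenone and installs the α-methoxy enone (C5=C6) in one step; the mild base leaves the alkenyl iodide alone.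

Step 16
Reactants: 20 1-[2-(tert-butyldimethylsilyloxy)ethyl]-6-endo-[(E)-2-iodo-1-methoxyethenyl]-3-methoxy-5-methylbicyclo[3.1.0]hex-3-en-2-one
Product: 21 (E)-2-{1-[2-(tert-butyldimethylsilyloxy)ethyl]-3-methoxy-5-methyl-2-oxobicyclo[3.1.0]hex-3-en-6-endo-yl}-2-methoxyethenyl acetate (acetoxy cis to the cyclopropane)
Conditions: CuI (20 mol %), 3,4,7,8-tetramethyl-1,10-phenanthroline, CsOAc, toluene, 50 °C
Reagents that add atoms: caesium acetate, [Cs+].CC(=O)[O-]
Why: Ullmann-type copper-catalysed C–O coupling of an alkenyl iodide with a carboxylate replaces iodine by acetoxy with retention of alkene geometry, so the acetoxy group inherits the position cis to the cyclopropane; the temperature is kept below that expected for the rearrangement of a substrate with an inward substituent.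

Step 17
Reactants: 21 (E)-2-{1-[2-(tert-butyldimethylsilyloxy)ethyl]-3-methoxy-5-methyl-2-oxobicyclo[3.1.0]hex-3-en-6-endo-yl}-2-methoxyethenyl acetate
Product: 22 1-[2-(tert-butyldimethylsilyloxy)ethyl]-3,5-dimethoxy-7-methyl-8-oxobicyclo[3.2.1]octa-2,6-dien-4-yl acetate (acetoxy syn to C8)
Conditions: toluene (degassed, 0.02 M), BHT (trace), 110 °C, base-washed glassware
Reagents that add atoms: none
Why: Concerted [3,3] sigmatropic (Cope) rearrangement of a cis-divinylcyclopropane unit, here the ring alkene C5=C6 and the endo alkenyl group C3=C4 on the cyclopropane C1–C2–C7; the closest known reaction type is the thermal rearrangement of endo-6-vinylbicyclo[3.1.0]hex-2-enes to bicyclo[3.2.1]octa-2,6-dienes, also the second stage of tandem cyclopropanation/Cope sequences. The bond C2–C7 breaks while C4–C5 forms suprafacially on both allyl fragments through a boat-shaped six-centre array, the only one the fused ring allows, and loss of cyclopropane strain makes the step irreversible. The six-membered ring C1–C2–C3–C4–C5–C8 closes by this sigmatropic ring expansion, the termini being held together by C1 and C8, and C2=C3 appears directly as the methyl enol ether while C6=C7 is left as a trisubstituted alkene. C5 is controlled by C1: C4 can reach only the face of C5 turned toward the cyclopropane, so the bridgehead methoxy configuration follows from C1. C4 is controlled by the enol geometry: the acetoxy group is cis to the cyclopropane (inward in the boat) and inward substituents end cis to the inward substituent of the other terminus, which is C8, hence acetoxy syn to C8 and hydrogen toward the C6=C7 bridge. The step needs the endo and not the exo alkenyl isomer, which the lactone tethers of steps 7 and 11 secure, and a single enol geometry, which the anti iodolactonisation of step 11 and the retentive steps 12 and 16 secure. It also needs rearrangement to outrun thermal loss of the enol acetate or homolytic epimerisation at C2; this is helped by the absence of any cis sp3 C–H for a homodienyl hydrogen shift and by C8 being a flat carbonyl carbon with no hydrogen to clash with the inward acetoxy oxygen.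

Step 18
Reactants: 22 1-[2-(tert-butyldimethylsilyloxy)ethyl]-3,5-dimethoxy-7-methyl-8-oxobicyclo[3.2.1]octa-2,6-dien-4-yl acetate; 23 4-iodo-1,2-dimethoxybenzene
Product: 24 1-[2-(tert-butyldimethylsilyloxy)ethyl]-6-exo-(3,4-dimethoxyphenyl)-3,5-dimethoxy-7-endo-methyl-8-oxobicyclo[3.2.1]oct-2-en-4-yl acetate (acetoxy syn to C8)
Conditions: Pd(OAc)2 (10 mol %), PPh3, HCO2Na, Bu4NCl, DMF, 70 °C
Reagents that add atoms: none
Why: Reductive Heck hydroarylation: the arylpalladium species adds syn to the exo face (C8 side) of the strained alkene C6=C7, the endo face being shielded by the C2–C4 bridge, with aryl going to the less substituted C6; formate then replaces palladium at C7 by hydrogen with retention, so aryl and the new C7–H are exo and the methyl group becomes endo.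

Step 19
Reactants: 24 1-[2-(tert-butyldimethylsilyloxy)ethyl]-6-exo-(3,4-dimethoxyphenyl)-3,5-dimethoxy-7-endo-methyl-8-oxobicyclo[3.2.1]oct-2-en-4-yl acetate
Product: 25 6-exo-(3,4-dimethoxyphenyl)-1-(2-hydroxyethyl)-3,5-dimethoxy-7-endo-methyl-8-oxobicyclo[3.2.1]oct-2-en-4-yl acetate
Conditions: Bu4NF, AcOH, THF, 0 °C → rt
Reagents that add atoms: none
Why: Fluoride cleavage of the primary silyl ether; buffering with acetic acid suppresses acetate migration or cleavage and avoids the acid that would hydrolyse the enol ether.

Step 20
Reactants: 25 6-exo-(3,4-dimethoxyphenyl)-1-(2-hydroxyethyl)-3,5-dimethoxy-7-endo-methyl-8-oxobicyclo[3.2.1]oct-2-en-4-yl acetate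
Product: 26 6-exo-(3,4-dimethoxyphenyl)-3,5-dimethoxy-7-endo-methyl-8-oxo-1-(2-oxoethyl)bicyclo[3.2.1]oct-2-en-4-yl acetate
Conditions: Dess–Martin periodinane, NaHCO3, CH2Cl2, 0 °C
Reagents that add atoms: none
Why: Buffered Dess–Martin oxidation of the primary alcohol to the aldehyde under neutral conditions that spare the enol ether, the acetate and the electron-rich arene.

Step 21
Reactants: 26 6-exo-(3,4-dimethoxyphenyl)-3,5-dimethoxy-7-endo-methyl-8-oxo-1-(2-oxoethyl)bicyclo[3.2.1]oct-2-en-4-yl acetate
Product: 27 CNP0221003.1, 1-allyl-6-exo-(3,4-dimethoxyphenyl)-3,5-dimethoxy-7-endo-methyl-8-oxobicyclo[3.2.1]oct-2-en-4-yl acetate (acetoxy syn to C8)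
Conditions: Ph3PCH3Br, KHMDS, THF, 0 °C; then 26 (1.1 equiv ylide), −78 → 0 °C
Reagents that add atoms: methyltriphenylphosphonium bromide, C[P+](c1ccccc1)(c1ccccc1)c1ccccc1.[Br-]
Why: Wittig methylenation of the aldehyde completes the allyl group; the unhindered aldehyde should react far faster than the bridging ketone flanked by two quaternary carbons, and a near-stoichiometric ylide at low temperature leaves the acetate intact.

## Compound list

1 | methyl 4,4-dimethoxy-3-oxobutanoate | COC(=O)CC(=O)C(OC)OC | starting material
2 | tert-butyl(2-iodoethoxy)dimethylsilane | CC(C)(C)[Si](C)(C)OCCI | starting material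
3 | methyl 2-[2-(tert-butyldimethylsilyloxy)ethyl]-4,4-dimethoxy-3-oxobutanoate (racemic) | COC(=O)C(CCO[Si](C)(C)C(C)(C)C)C(=O)C(OC)OC | intermediate
4 | methyl (2E)-2-[2-(tert-butyldimethylsilyloxy)ethyl]-4,4-dimethoxy-3-(4-methylbenzenesulfonyloxy)but-2-enoate | COC(=O)/C(CCO[Si](C)(C)C(C)(C)C)=C(OS(=O)(=O)c1ccc(C)cc1)\C(OC)OC | intermediate
5 | methyl (2Z)-2-[2-(tert-butyldimethylsilyloxy)ethyl]-4,4-dimethoxy-3-methylbut-2-enoate | COC(=O)/C(CCO[Si](C)(C)C(C)(C)C)=C(C)\C(OC)OC | intermediate
6 | (2Z)-2-[2-(tert-butyldimethylsilyloxy)ethyl]-4,4-dimethoxy-3-methylbut-2-en-1-ol | OC/C(CCO[Si](C)(C)C(C)(C)C)=C(C)\C(OC)OC | intermediate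
7 | bromoacetyl bromide | O=C(Br)CBr | starting material
8 | (2Z)-2-[2-(tert-butyldimethylsilyloxy)ethyl]-4,4-dimethoxy-3-methylbut-2-en-1-yl bromoacetate | BrCC(=O)OC/C(CCO[Si](C)(C)C(C)(C)C)=C(C)\C(OC)OC | intermediate
9 | (2Z)-2-[2-(tert-butyldimethylsilyloxy)ethyl]-4,4-dimethoxy-3-methylbut-2-en-1-yl diazoacetate | [N-]=[N+]=CC(=O)OC/C(CCO[Si](C)(C)C(C)(C)C)=C(C)\C(OC)OC | intermediate
10 | (1S,5R,6S)-5-[2-(tert-butyldimethylsilyloxy)ethyl]-6-(dimethoxymethyl)-6-methyl-3-oxabicyclo[3.1.0]hexan-2-one | O=C1OC[C@@]2(CCO[Si](C)(C)C(C)(C)C)[C@@](C)(C(OC)OC)[C@@H]12 | intermediate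
11 | (1S,5R,6S)-5-[2-(tert-butyldimethylsilyloxy)ethyl]-6-(dimethoxymethyl)-6-methyl-3-oxabicyclo[3.1.0]hexan-2-ol (anomers) | OC1OC[C@@]2(CCO[Si](C)(C)C(C)(C)C)[C@@](C)(C(OC)OC)[C@@H]12 | intermediate
12 | [(1R,2S,3S)-1-[2-(tert-butyldimethylsilyloxy)ethyl]-2-(dimethoxymethyl)-3-ethynyl-2-methylcyclopropyl]methanol | OC[C@@]1(CCO[Si](C)(C)C(C)(C)C)[C@@](C)(C(OC)OC)[C@H]1C#C | intermediate
13 | (1R,2S,3R)-1-[2-(tert-butyldimethylsilyloxy)ethyl]-2-(dimethoxymethyl)-3-ethynyl-2-methylcyclopropane-1-carboxylic acid | OC(=O)[C@@]1(CCO[Si](C)(C)C(C)(C)C)[C@@](C)(C(OC)OC)[C@H]1C#C | intermediate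
14 | (1R,4E,5R,6S)-1-[2-(tert-butyldimethylsilyloxy)ethyl]-6-(dimethoxymethyl)-4-(iodomethylidene)-6-methyl-3-oxabicyclo[3.1.0]hexan-2-one | O=C1O/C(=C/I)[C@@H]2[C@](C)(C(OC)OC)[C@]12CCO[Si](C)(C)C(C)(C)C | intermediate
15 | potassium (E)-enolate of the 3-(iodoacetyl)cyclopropane methyl ester (oxygen trans to iodine) | [K+].COC(=O)[C@@]1(CCO[Si](C)(C)C(C)(C)C)[C@@](C)(C(OC)OC)[C@H]1/C([O-])=C\I | intermediate
16 | methyl 1-[2-(tert-butyldimethylsilyloxy)ethyl]-2-(dimethoxymethyl)-3-[(E)-2-iodo-1-methoxyethenyl]-2-methylcyclopropane-1-carboxylate | COC(=O)[C@@]1(CCO[Si](C)(C)C(C)(C)C)[C@@](C)(C(OC)OC)[C@H]1/C(OC)=C\I | intermediate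
17 | diethyl (methoxymethyl)phosphonate | CCOP(=O)(COC)OCC | starting material
18 | diethyl (2-{1-[2-(tert-butyldimethylsilyloxy)ethyl]-2-(dimethoxymethyl)-3-[(E)-2-iodo-1-methoxyethenyl]-2-methylcyclopropyl}-1-methoxy-2-oxoethyl)phosphonate | CCOP(=O)(OCC)C(OC)C(=O)[C@@]1(CCO[Si](C)(C)C(C)(C)C)[C@@](C)(C(OC)OC)[C@H]1/C(OC)=C\I | intermediate
19 | diethyl (2-{1-[2-(tert-butyldimethylsilyloxy)ethyl]-2-formyl-3-[(E)-2-iodo-1-methoxyethenyl]-2-methylcyclopropyl}-1-methoxy-2-oxoethyl)phosphonate | CCOP(=O)(OCC)C(OC)C(=O)[C@@]1(CCO[Si](C)(C)C(C)(C)C)[C@@](C)(C=O)[C@H]1/C(OC)=C\I | intermediate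
20 | 1-[2-(tert-butyldimethylsilyloxy)ethyl]-6-endo-[(E)-2-iodo-1-methoxyethenyl]-3-methoxy-5-methylbicyclo[3.1.0]hex-3-en-2-one | CC(C)(C)[Si](C)(C)OCC[C@]12C(=O)C(OC)=C[C@@]1(C)[C@H]2/C(OC)=C\I | intermediate
21 | (E)-2-{1-[2-(tert-butyldimethylsilyloxy)ethyl]-3-methoxy-5-methyl-2-oxobicyclo[3.1.0]hex-3-en-6-endo-yl}-2-methoxyethenyl acetate | CC(C)(C)[Si](C)(C)OCC[C@]12C(=O)C(OC)=C[C@@]1(C)[C@H]2/C(OC)=C\OC(C)=O | intermediate
22 | 1-[2-(tert-butyldimethylsilyloxy)ethyl]-3,5-dimethoxy-7-methyl-8-oxobicyclo[3.2.1]octa-2,6-dien-4-yl acetate (acetoxy syn to C8) | CC(C)(C)[Si](C)(C)OCC[C@]12C=C(OC)[C@H](OC(C)=O)[C@](OC)(C1=O)C=C2C | intermediate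
23 | 4-iodo-1,2-dimethoxybenzene | COc1ccc(I)cc1OC | starting material
24 | 1-[2-(tert-butyldimethylsilyloxy)ethyl]-6-exo-(3,4-dimethoxyphenyl)-3,5-dimethoxy-7-endo-methyl-8-oxobicyclo[3.2.1]oct-2-en-4-yl acetate | CC(C)(C)[Si](C)(C)OCC[C@]12C=C(OC)[C@H](OC(C)=O)[C@](OC)(C1=O)[C@H](c1ccc(OC)c(OC)c1)[C@H]2C | intermediate
25 | 6-exo-(3,4-dimethoxyphenyl)-1-(2-hydroxyethyl)-3,5-dimethoxy-7-endo-methyl-8-oxobicyclo[3.2.1]oct-2-en-4-yl acetate | OCC[C@]12C=C(OC)[C@H](OC(C)=O)[C@](OC)(C1=O)[C@H](c1ccc(OC)c(OC)c1)[C@H]2C | intermediate
26 | 6-exo-(3,4-dimethoxyphenyl)-3,5-dimethoxy-7-endo-methyl-8-oxo-1-(2-oxoethyl)bicyclo[3.2.1]oct-2-en-4-yl acetate | O=CC[C@]12C=C(OC)[C@H](OC(C)=O)[C@](OC)(C1=O)[C@H](c1ccc(OC)c(OC)c1)[C@H]2C | intermediate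
27 | CNP0221003.1, 1-allyl-6-exo-(3,4-dimethoxyphenyl)-3,5-dimethoxy-7-endo-methyl-8-oxobicyclo[3.2.1]oct-2-en-4-yl acetate | C=CC[C@]12C=C(OC)[C@H](OC(C)=O)[C@](OC)(C1=O)[C@H](c1ccc(OC)c(OC)c1)[C@H]2C | target

## Step count and least certain steps

Total step count: 21. Longest linear sequence: 21 steps (1 → 27); compounds 2, 7, 17 and 23 enter as purchased building blocks.

Step 17 (key step). The acetoxy group must pass beneath the C8 carbonyl in the boat, so the rearrangement may be slow. At the temperature then needed, thermal loss of the enol acetate or homolytic opening and epimerisation at C2 could compete. Fallback from 20: copper-catalysed etherification with 4-methoxybenzyl alcohol (CuI, tetramethylphenanthroline, Cs2CO3) should give, with retention, the 4-methoxybenzyl enol ether F1, a thermally robust and more electron-rich alkenyl partner. Heating F1 should give the rearranged bicyclic 4-methoxybenzyl ether F2. Buffered DDQ cleavage should give the C4 alcohol F3, and Ac2O/DMAP returns to the route at 22.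

Step 18. Carbopalladation of a trisubstituted alkene between two quaternary carbons may be slow, and β-hydride elimination from the tertiary alkylpalladium toward the methyl group may outrun formate capture. Fallback from 22 and 23: run the Heck arylation without a hydride source (Pd(OAc)2, PPh3, Ag2CO3) so that this elimination is the intended path to the 7-methylidene compound F4. Hydrogenation of the exocyclic alkene from the exo face (H2, RhCl(PPh3)3), which leaves the trisubstituted enol ether untouched, rejoins the route at 24.

Step 16. Carboxylates are weak partners in Ullmann-type alkenylation and the iodide is hindered. A higher temperature could start the rearrangement of the iodide itself, or lose the alkene geometry. Fallback from 20: Miyaura borylation (B2pin2, PdCl2(PPh3)2, KOPh, toluene, 50 °C) should give the pinacol alkenylboronate F5 with retention. A Chan–Lam-type acetoxylation with Cu(OAc)2, pyridine and air at room temperature then returns to 21.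

Step 12. The enolate could be methylated on carbon, or lose its geometry through proton exchange, or attack the new ester in a Claisen-type closure. Fallback from 14: let the lithium salt of 17 (2 equiv) open the enol lactone, so that no ester is ever present, then methylate the more basic iodoenolate oxygen in the same flask with one equivalent of MeOTf. This leads directly to 18 and passes through no new isolable compound (F0).

Step 7. Facial discrimination on a tetrasubstituted alkene may be incomplete, and carbene dimerisation may compete with addition to the hindered alkene. Fallback from 9: achiral Rh2(OAc)4 should give 10 together with its mirror-image lactone F6 as the racemate. Resolution by preparative chromatography on a chiral stationary phase returns to the route at 10.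

## Further compounds

F1 | step 17 | 1-[2-(tert-butyldimethylsilyloxy)ethyl]-3-methoxy-6-endo-{(E)-1-methoxy-2-[(4-methoxybenzyl)oxy]ethenyl}-5-methylbicyclo[3.1.0]hex-3-en-2-one | CC(C)(C)[Si](C)(C)OCC[C@]12C(=O)C(OC)=C[C@@]1(C)[C@H]2/C(OC)=C\OCc1ccc(OC)cc1
F2 | step 17 | 1-[2-(tert-butyldimethylsilyloxy)ethyl]-3,5-dimethoxy-4-[(4-methoxybenzyl)oxy]-7-methylbicyclo[3.2.1]octa-2,6-dien-8-one (ether syn to C8) | CC(C)(C)[Si](C)(C)OCC[C@]12C=C(OC)[C@H](OCc3ccc(OC)cc3)[C@](OC)(C1=O)C=C2C
F3 | step 17 | 1-[2-(tert-butyldimethylsilyloxy)ethyl]-4-hydroxy-3,5-dimethoxy-7-methylbicyclo[3.2.1]octa-2,6-dien-8-one (hydroxyl syn to C8) | CC(C)(C)[Si](C)(C)OCC[C@]12C=C(OC)[C@H](O)[C@](OC)(C1=O)C=C2C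
F4 | step 18 | 1-[2-(tert-butyldimethylsilyloxy)ethyl]-6-exo-(3,4-dimethoxyphenyl)-3,5-dimethoxy-7-methylidene-8-oxobicyclo[3.2.1]oct-2-en-4-yl acetate | CC(C)(C)[Si](C)(C)OCC[C@]12C=C(OC)[C@H](OC(C)=O)[C@](OC)(C1=O)[C@H](c1ccc(OC)c(OC)c1)C2=C
F5 | step 16 | 1-[2-(tert-butyldimethylsilyloxy)ethyl]-3-methoxy-6-endo-[(E)-1-methoxy-2-(4,4,5,5-tetramethyl-1,3,2-dioxaborolan-2-yl)ethenyl]-5-methylbicyclo[3.1.0]hex-3-en-2-one | CC(C)(C)[Si](C)(C)OCC[C@]12C(=O)C(OC)=C[C@@]1(C)[C@H]2/C(OC)=C\B1OC(C)(C)C(C)(C)O1
F0 | step 12 | none | none
F6 | step 7 | (1R,5S,6R)-5-[2-(tert-butyldimethylsilyloxy)ethyl]-6-(dimethoxymethyl)-6-methyl-3-oxabicyclo[3.1.0]hexan-2-one (mirror image of 10, formed with it as the racemate) | O=C1OC[C@]2(CCO[Si](C)(C)C(C)(C)C)[C@](C)(C(OC)OC)[C@H]12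
A1 | alternative 1 | 1-allyl-6-exo-(3,4-dimethoxyphenyl)-5-methoxy-7-methylidenebicyclo[3.2.1]octane-4,8-dione | C=CC[C@]12CCC(=O)[C@](OC)(C1=O)[C@H](c1ccc(OC)c(OC)c1)C2=C
A2 | alternative 2 | 1-[2-(tert-butyldimethylsilyloxy)ethyl]-5,8,8-trimethoxy-7-methyl-4-(1-phenylethoxy)bicyclo[3.2.1]oct-6-en-3-one (configuration of the 1-phenylethyl auxiliary not encoded in the SMILES) | CC(C)(C)[Si](C)(C)OCC[C@]12CC(=O)[C@H](OC(C)c3ccccc3)[C@](OC)(C1(OC)OC)C=C2C
A3 | alternative 3 | 1-allyl-6-exo-(3,4-dimethoxyphenyl)-5-hydroxy-3-methoxy-7-endo-methyl-8-oxobicyclo[3.2.1]oct-2-en-4-yl acetate | C=CC[C@]12C=C(OC)[C@H](OC(C)=O)[C@](O)(C1=O)[C@H](c1ccc(OC)c(OC)c1)[C@H]2C
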